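Your three earlier runs differ in one ratio, r, the substrate over the coupling partner as charged: 0.417 on Tuesday, 0.833 on Thursday and 1.67 on Monday. In that order the highest reading of first product falls: 35.6%, 32.0%, 25.4%.

| setting | Thursday's | Tuesday's | Monday's | dawn | midnight | summer |
|---|---|---|---|---|---|---|
| substrate | 20 mM | 10 mM | 40 mM | 20 mM | 20 mM (fed, over 1.0 min) | 20 mM |
| coupling partner | 24 mM | 24 mM | 24 mM | 24.0 mM | 24.0 mM | 24.0 mM (fed, over 1.0 min) |
| remark | run made earlier | run made earlier | run made earlier | everything together at the start | all else is in the flask from the start; the feed brings no volume worth counting | all else is in the flask from the start; the feed brings no volume worth counting |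
| time |  |  |  | 2.5 min | 2.5 min | 2.5 min |

| Thursday's: time / min | Thursday's: first product / % | Tuesday's: time / s | Tuesday's: first product / % | Monday's: time / s | Monday's: first product / % |
|---|---|---|---|---|---|
| 0.167 | 16.9 | 10.0 | 17.5 | 20.0 | 20.1 |
| 0.500 | 29.4 | 15.0 | 24.1 | 40.0 | 24.0 |
| 0.833 | 31.6 | 25.0 | 31.0 | 60.0 | 24.8 |
| 1.33 | 32.0 | 40.0 | 35.6 | 80.0 | 25.4 |
| 2.00 | 29.3 | 80.0 | 34.7 | 90.0 | 24.9 |
| 2.50 | 27.7 | 120 | 29.8 | 120 | 24.7 |

(standard deviation of a reading: 0.3 percentage points)

1. the flask with the highest amount of first product, in percent of the substrate charged ("all alike" if they lie within 1.5 percentage points) (dawn / midnight / summer / all alike)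
2. final first product, as a percentage of the substrate charged, in dawn
3. final first product, as a percentage of the substrate charged, in midnight
4. final first product, as a percentage of the substrate charged, in summer

- the numbers in the tables scatter by 0.3 percentage points (one standard deviation)

Write the balance of the substrate, the limiting reagent by charge in the new flasks (20 mM against 24.0 mM). It leaves by coupling, at a pace that goes with substrate times partner. As those falling peaks suggest, it may also leave by a loss to itself, at a pace that goes with substrate squared. The loss per coupling then goes with r.

The bench rule says that equal charges give equal yield, and each new flask holds 1.20 equivalents of partner. Applied honestly, every flask should end like Thursday's run, at 27.7%. That suits dawn, which repeats Thursday's recipe. The rule stops working once the feed is not short against the reaction: feed time over the time of Thursday's peak reading is 0.752, so during the feed r in midnight and in summer is not the charged r.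

My own reckoning takes r at 0.500 min into the feed, counting nothing as reacted. Summer then has the whole substrate against half the partner, so its mid-feed ratio is 1.67, matching Monday's. Midnight has 0.417, matching Tuesday's. I commit to the order midnight, dawn, summer, with summer no higher than Monday's peak reading and midnight under Tuesday's.

The forecast names midnight, with 27.7% for dawn, 30.5% for midnight and 24.5% for summer (range 20.5% to 28.5%); its ground for the low summer figure is that summer “leaves substrate high while partner is scarce”.

The flasks give 27.4% in dawn, 31.0% in midnight and 20.7% in summer, so midnight leads, and summer stands above the low end of the forecast's range by 0.20 percentage points.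

2 substrate → homo dimer (k = 0.440 M⁻¹ s⁻¹); coupling partner + first product → double product (k = 0.760 M⁻¹ s⁻¹); substrate + coupling partner → first product (k = 1.00 M⁻¹ s⁻¹); coupling partner + double product → triple product (k = 0.360 M⁻¹ s⁻¹) Now raise summer's substrate to 50 mM and change nothing else. The same reckoning moves the mid-feed ratio from 1.67 to 4.17. That neighbouring flask ends with 13.5% first product against summer's 20.7%, and its homo dimer holds 69.2% of the substrate charged, against 46.3% in summer.

The earlier runs and the new flask are calculated for an exercise.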